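**Plan**

1. Retrosynthetic cuts: first the lactone C–O bond at the carbinol carbon, then the bond from the lactone carbonyl carbon to its α-carbon (back to a bridging ketone). Next, together, the two bonds joining the four-carbon enone chain to the benzylic CH and to the methyl-bearing quaternary carbon: a (4+3) disconnection to a 2-methoxyallyl cation lying in the six-membered ring. That cation is traced to a chloro(methoxy)cyclopropane fused to an indene.
2. Enabling feature: benzylic CH, lactone α-CH and C(CH3) are three contiguous atoms of the tetralin ring and also bridgehead–bridge–bridgehead of the bicyclo[4.3.1]decane this ring forms with the cycloheptenone. A C3 unit bonded at both ends inside a six-membered ring is the trace of a cyclic allyl cation, which a cyclopropyl cation fused to a five-membered ring gives on electrocyclic opening.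
3. Forward ring order: benzene ring (bought) → five-membered ring (Friedel–Crafts acylation) → three-membered ring (carbene addition) → step 8, where the three- and five-membered rings merge into the six-membered ring while the seven-membered ring closes → γ-lactone last.
4. Stereochemistry: both bridgeheads are set in step 8 (a chiral thiourea ion pair selects the enantioface of the planar cation; the second centre follows by ring constraint). The lactone α-carbon is set by thermodynamic equilibration of the aldehyde (step 11), the carbinol carbon by the geometry of the intramolecular displacement (step 13).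
5. Both bromines enter in step 2, where symmetry fixes their positions.

Key step: step 8

Assumption: the sense of induction of the thiourea in step 8 cannot be predicted with certainty; the handedness that delivers 14 is meant, and the first run settles the choice.

Remark on names: locants of the bridged compounds 13–19 follow 5,10-methanobenzo[9]annulene numbering (C5 benzylic bridgehead, C6–C9 four-carbon bridge, C10 methyl-bearing bridgehead, C11 gem-dimethyl carbon, C12 one-carbon bridge).

**Route**

Step 1
Reactants: 1 ethylbenzene; 2 3-methylbut-2-enoic acid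
Product: 3 3-(4-ethylphenyl)-3-methylbutanoic acid
Conditions: AlCl3 (2.5 equiv), 1 as solvent, 0 → 25 °C
Reagents that add atoms: none
Why: Friedel–Crafts alkylation (hydroarylation) through the tertiary β-cation of the acid, which should attack ethylbenzene para to the ethyl group for steric reasons; no stereocentre is formed.

Step 2
Reactants: 3 3-(4-ethylphenyl)-3-methylbutanoic acid
Product: 4 3-(3,5-dibromo-4-ethylphenyl)-3-methylbutanoic acid
Conditions: Br2 (2.2 equiv), FeBr3 (5 mol%), CH2Cl2, 0 → 25 °C, dark
Reagents that add atoms: bromine, BrBr
Why: Electrophilic aromatic bromination should occur twice ortho to the ethyl group, because the positions next to the quaternary benzylic carbon are shielded and the mirror symmetry of 3 makes the two reacting positions equivalent; no stereocentre.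

Step 3
Reactants: 4 3-(3,5-dibromo-4-ethylphenyl)-3-methylbutanoic acid
Product: 5 5,7-dibromo-6-ethyl-3,3-dimethyl-2,3-dihydro-1H-inden-1-one
Conditions: CF3SO3H (5 equiv), ClCH2CH2Cl, 60 °C
Reagents that add atoms: none
Why: Intramolecular Friedel–Crafts acylation via the acylium ion closes the five-membered ring at either of the two equivalent positions ortho to the side chain (ortho and para to bromine), helped by the gem-dimethyl group; no stereocentre.

Step 4
Reactants: 5 5,7-dibromo-6-ethyl-3,3-dimethyl-2,3-dihydro-1H-inden-1-one
Product: 6 5,7-dibromo-6-ethyl-2,3,3-trimethyl-2,3-dihydro-1H-inden-1-one (racemic)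
Conditions: LiN(SiMe3)2 (1.1 equiv), THF, −78 °C; CH3I, −78 → 0 °C
Reagents that add atoms: iodomethane, CI
Why: Alkylation of the only possible enolate with a small electrophile; the new stereocentre is racemic and is destroyed in step 5.

Step 5
Reactants: 6 5,7-dibromo-6-ethyl-2,3,3-trimethyl-2,3-dihydro-1H-inden-1-one
Product: 8 4,6-dibromo-5-ethyl-1,1,2-trimethyl-1H-indene, via indanol 7 (not isolated)
Conditions: NaBH4, MeOH/THF, 0 → 25 °C; then TsOH·H2O (10 mol%), PhMe, 90 °C, azeotropic removal of water
Reagents that add atoms: none
Why: Hydride reduction followed by acid-catalysed E1 dehydration through the benzylic cation, which can lose a proton only from the adjacent methine and so should give the single trisubstituted alkene; all stereocentres disappear.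

Step 6
Reactants: 8 4,6-dibromo-5-ethyl-1,1,2-trimethyl-1H-indene
Product: 9 2,4-dibromo-1-chloro-3-ethyl-1-methoxy-6,6,6a-trimethyl-1,1a,6,6a-tetrahydrocyclopropa[a]indene (racemic; both epimers at C1)
Conditions: Cl2CHOCH3 (4 equiv), CH3Li·LiI (3.5 equiv, slow addition), Et2O, −20 → 0 °C; crude product filtered through basic alumina and used at once
Reagents that add atoms: dichloromethyl methyl ether, COC(Cl)Cl
Why: α-Elimination gives chloro(methoxy)carbene, which should add in a stereospecific (2+1) cycloaddition to the electron-rich styrene-type double bond (alkoxyhalocarbene cyclopropanation); the ring fusion is necessarily cis, the product is racemic, and both C1 epimers serve in step 8, so no selectivity is needed.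

Step 7
Reactants: 10 but-3-en-2-one
Product: 11 tert-butyl(buta-1,3-dien-2-yloxy)dimethylsilane
Conditions: t-BuMe2SiOTf, Et3N, Et2O, 0 → 25 °C
Reagents that add atoms: tert-butyldimethylsilyl trifluoromethanesulfonate, CC(C)(C)[Si](C)(C)OS(=O)(=O)C(F)(F)F
Why: Soft enolisation of the enone (O-silylation, then deprotonation of the methyl group by the amine) is the standard preparation of 2-silyloxybutadienes; no stereocentre.

Step 8
Reactants: 9 2,4-dibromo-1-chloro-3-ethyl-1-methoxy-6,6,6a-trimethyl-1,1a,6,6a-tetrahydrocyclopropa[a]indene; 11 tert-butyl(buta-1,3-dien-2-yloxy)dimethylsilane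
Product: 14 (5R,10S)-2,4-dibromo-7-[(tert-butyldimethylsilyl)oxy]-3-ethyl-10,11,11-trimethyl-6,9,10,11-tetrahydro-5H-5,10-methanobenzo[9]annulen-12-one, via 2-methoxyallyl cation chloride ion pair 12 (not isolated), via O-methyl oxocarbenium chloride 13 (not isolated)
Conditions: 11 (3 equiv), 1-[3,5-bis(trifluoromethyl)phenyl]-3-[3,3-dimethyl-1-oxo-1-(2-phenylpyrrolidin-1-yl)butan-2-yl]thiourea (10 mol%; the unlike diastereomer, as the enantiomer that furnishes (5R,10S)-14), 4 Å molecular sieves, PhMe, −40 → 0 °C, then 25 °C
Reagents that add atoms: none
Why: Proposed new method: the thiourea binds the chloride of the α-chloro ether 9 and the 1-methoxycyclopropyl cation opens by two-electron disrotatory electrocyclic cleavage of the C1a–C6a bond shared by the three- and five-membered rings (the epimer with chloride cis to the indane ring directly, the other after ionisation and chloride return), so that the five-membered ring grows by one carbon into the six-membered ring of the 2-methoxyallyl cation 12; 12 then adds across the termini of diene 11 in a stepwise (4+3) cycloaddition, and the bound chloride removes the O-methyl group of 13 as chloromethane, which frees the catalyst. The closest known reaction types are the silver-promoted (4+3) cycloaddition of 2-methoxyallyl cations from 2-methoxyallyl halides with 1,3-dienes, the thermal ring enlargement of fused 1-alkoxy-1-chlorocyclopropanes, and anion-binding catalysis by chiral hydrogen-bond donors in additions of silyl enol ethers to oxocarbenium ions made from α-chloro ethers. The six-membered ring is not closed by a new bond but arises by the ring expansion, whereas the seven-membered ring is closed by an intermolecular C5–C6 bond followed by a 7-endo-trig attack of the fully substituted enol ether carbon (C10) on the CH2 terminus of the silyloxyallyl cation. The benzylic stereocentre C5 is set in the first C–C bond formation by the face of the planar cation that the chiral ion pair leaves open, and the quaternary stereocentre C10 follows from it, because the four-carbon chain can bridge the two termini on one face only. The step needs head-to-head regioselectivity, secured by the unhindered benzylic terminus (the other terminus is tertiary and flanked by the gem-dimethyl carbon) and by the polarisation of 11 (the CH2 next to the silyloxy carbon is the most nucleophilic). It also needs (4+3) rather than (3+2) closure, secured because closure at the oxocarbenium carbon would join two fully substituted carbons, while the bulky silyl group slows desilylation so that ring closure can compete.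

Step 9
Reactants: 14 (5R,10S)-2,4-dibromo-7-[(tert-butyldimethylsilyl)oxy]-3-ethyl-10,11,11-trimethyl-6,9,10,11-tetrahydro-5H-5,10-methanobenzo[9]annulen-12-one
Product: 15 (5S,10S)-2,4-dibromo-7-[(tert-butyldimethylsilyl)oxy]-3-ethyl-12-(methoxymethylidene)-10,11,11-trimethyl-6,9,10,11-tetrahydro-5H-5,10-methanobenzo[9]annulene (E/Z mixture)
Conditions: CH3OCH2PPh3Cl (3 equiv), KN(SiMe3)2 (2.8 equiv), THF, 0 → 50 °C
Reagents that add atoms: (methoxymethyl)triphenylphosphonium chloride, COC[P+](c1ccccc1)(c1ccccc1)c1ccccc1.[Cl-]
Why: Wittig olefination with the methoxymethylene ylide on a ketone that cannot enolise (one α-carbon is a bridgehead, the other quaternary) and therefore tolerates the basic ylide, while the silyl enol ether and the aryl bromides should be inert; the enol ether geometry is of no consequence.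

Step 10
Reactants: 15 (5S,10S)-2,4-dibromo-7-[(tert-butyldimethylsilyl)oxy]-3-ethyl-12-(methoxymethylidene)-10,11,11-trimethyl-6,9,10,11-tetrahydro-5H-5,10-methanobenzo[9]annulene
Product: 16 (5S,10S)-2,4-dibromo-3-ethyl-12-(methoxymethylidene)-10,11,11-trimethyl-5,6,10,11-tetrahydro-7H-5,10-methanobenzo[9]annulen-7-one
Conditions: Pd(OAc)2 (1.2 equiv), CH3CN, 40 °C
Reagents that add atoms: none
Why: Saegusa–Ito oxidation, in which the silyl enol ether is transmetalated to a palladium enolate that undergoes β-hydride elimination toward the CH2 next to the quaternary carbon, so the enone forms regiospecifically; the methyl enol ether carries no silyl group and should stay, and no stereocentre is touched.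

Step 11
Reactants: 16 (5S,10S)-2,4-dibromo-3-ethyl-12-(methoxymethylidene)-10,11,11-trimethyl-5,6,10,11-tetrahydro-7H-5,10-methanobenzo[9]annulen-7-one
Product: 17 (5S,10R,12R)-2,4-dibromo-3-ethyl-10,11,11-trimethyl-7-oxo-6,7,10,11-tetrahydro-5H-5,10-methanobenzo[9]annulene-12-carbaldehyde
Conditions: 2 M HCl, THF, 25 → 40 °C
Reagents that add atoms: water, O
Why: Acid hydrolysis of the enol ether through its oxocarbenium ion gives the aldehyde, whose α-stereocentre (C12) equilibrates through the enol and should settle with the formyl group over the seven-membered ring, away from the axial methyl of the gem-dimethyl carbon on the other side (thermodynamic control); the enone α-carbon is sp2, so no transannular aldol can interfere.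

Step 12
Reactants: 17 (5S,10R,12R)-2,4-dibromo-3-ethyl-10,11,11-trimethyl-7-oxo-6,7,10,11-tetrahydro-5H-5,10-methanobenzo[9]annulene-12-carbaldehyde
Product: 18 (5S,10R,12R)-2,4-dibromo-3-ethyl-10,11,11-trimethyl-7-oxo-6,7,10,11-tetrahydro-5H-5,10-methanobenzo[9]annulene-12-carboxylic acid
Conditions: NaClO2, NaH2PO4, 2-methylbut-2-ene, t-BuOH/H2O, 0 → 25 °C
Reagents that add atoms: sodium chlorite, [Na+].[O-]Cl=O
Why: Pinnick oxidation is selective for the aldehyde in the presence of the enone and the aryl bromides, and the weakly acidic buffer should leave the α-stereocentre unchanged.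

Step 13
Reactants: 18 (5S,10R,12R)-2,4-dibromo-3-ethyl-10,11,11-trimethyl-7-oxo-6,7,10,11-tetrahydro-5H-5,10-methanobenzo[9]annulene-12-carboxylic acid
Product: 20 salimabromide, via lithium 6-iodo carboxylate 19 (not isolated)
Conditions: LiN(SiMe3)2 (2.3 equiv), THF, −78 °C; I2 (1.1 equiv), −78 → 25 °C
Reagents that add atoms: none
Why: Iodination of the cross-conjugated enolate at C6 (the only enolisable position of the enone, since the γ-carbon is quaternary; the base also reopens any conjugate-addition lactone of 18) followed by intramolecular SN2 displacement of iodide by the carboxylate (5-exo-tet) is the classical lactonisation of an α-halo ketone acid; the carbinol stereocentre can arise only with oxygen on the face that carries the carboxylate, and the iodo epimers should interconvert by iodide exchange.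

**Compound list**

1 | ethylbenzene | CCc1ccccc1 | starting material
2 | 3-methylbut-2-enoic acid | CC(C)=CC(=O)O | starting material
3 | 3-(4-ethylphenyl)-3-methylbutanoic acid | CCc1ccc(cc1)C(C)(C)CC(=O)O | intermediate
4 | 3-(3,5-dibromo-4-ethylphenyl)-3-methylbutanoic acid | CCc1c(Br)cc(cc1Br)C(C)(C)CC(=O)O | intermediate
5 | 5,7-dibromo-6-ethyl-3,3-dimethyl-2,3-dihydro-1H-inden-1-one | CCc1c(Br)cc2c(c1Br)C(=O)CC2(C)C | intermediate
6 | 5,7-dibromo-6-ethyl-2,3,3-trimethyl-2,3-dihydro-1H-inden-1-one (racemic) | CCc1c(Br)cc2c(c1Br)C(=O)C(C)C2(C)C | intermediate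
7 | 5,7-dibromo-6-ethyl-2,3,3-trimethyl-2,3-dihydro-1H-inden-1-ol (racemic diastereomer mixture; not isolated) | CCc1c(Br)cc2c(c1Br)C(O)C(C)C2(C)C | intermediate
8 | 4,6-dibromo-5-ethyl-1,1,2-trimethyl-1H-indene | CCc1c(Br)cc2c(c1Br)C=C(C)C2(C)C | intermediate
9 | 2,4-dibromo-1-chloro-3-ethyl-1-methoxy-6,6,6a-trimethyl-1,1a,6,6a-tetrahydrocyclopropa[a]indene (racemic, cis-fused, both C1 epimers) | CCc1c(Br)cc2c(c1Br)C1C(Cl)(OC)C1(C)C2(C)C | intermediate
10 | but-3-en-2-one | CC(=O)C=C | starting material
11 | tert-butyl(buta-1,3-dien-2-yloxy)dimethylsilane | C=CC(=C)O[Si](C)(C)C(C)(C)C | intermediate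
12 | 6,8-dibromo-7-ethyl-2-methoxy-3,4,4-trimethyl-1,4-dihydronaphthalen-1-ylium chloride (allyl cation over C1–C2–C3, ion pair held by the thiourea; not isolated) | CCc1c(Br)cc2c(c1Br)[CH+]C(OC)=C(C)C2(C)C.[Cl-] | intermediate
13 | O-methyl oxocarbenium chloride of 14, (5R,10S) (not isolated) | CCc1c(Br)cc2c(c1Br)[C@H]1CC(O[Si](C)(C)C(C)(C)C)=CC[C@](C)(C1=[O+]C)C2(C)C.[Cl-] | intermediate
14 | (5R,10S)-2,4-dibromo-7-[(tert-butyldimethylsilyl)oxy]-3-ethyl-10,11,11-trimethyl-6,9,10,11-tetrahydro-5H-5,10-methanobenzo[9]annulen-12-one | CCc1c(Br)cc2c(c1Br)[C@H]1CC(O[Si](C)(C)C(C)(C)C)=CC[C@](C)(C1=O)C2(C)C | intermediate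
15 | (5S,10S)-2,4-dibromo-7-[(tert-butyldimethylsilyl)oxy]-3-ethyl-12-(methoxymethylidene)-10,11,11-trimethyl-6,9,10,11-tetrahydro-5H-5,10-methanobenzo[9]annulene (E/Z mixture) | CCc1c(Br)cc2c(c1Br)[C@H]1CC(O[Si](C)(C)C(C)(C)C)=CC[C@](C)(C1=COC)C2(C)C | intermediate
16 | (5S,10S)-2,4-dibromo-3-ethyl-12-(methoxymethylidene)-10,11,11-trimethyl-5,6,10,11-tetrahydro-7H-5,10-methanobenzo[9]annulen-7-one | CCc1c(Br)cc2c(c1Br)[C@H]1CC(=O)C=C[C@](C)(C1=COC)C2(C)C | intermediate
17 | (5S,10R,12R)-2,4-dibromo-3-ethyl-10,11,11-trimethyl-7-oxo-6,7,10,11-tetrahydro-5H-5,10-methanobenzo[9]annulene-12-carbaldehyde | CCc1c(Br)cc2c(c1Br)[C@H]1CC(=O)C=C[C@](C)([C@@H]1C=O)C2(C)C | intermediate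
18 | (5S,10R,12R)-2,4-dibromo-3-ethyl-10,11,11-trimethyl-7-oxo-6,7,10,11-tetrahydro-5H-5,10-methanobenzo[9]annulene-12-carboxylic acid | CCc1c(Br)cc2c(c1Br)[C@H]1CC(=O)C=C[C@](C)([C@@H]1C(=O)O)C2(C)C | intermediate
19 | lithium (5S,10R,12R)-2,4-dibromo-3-ethyl-6-iodo-10,11,11-trimethyl-7-oxo-6,7,10,11-tetrahydro-5H-5,10-methanobenzo[9]annulene-12-carboxylate (C6 epimers; not isolated) | CCc1c(Br)cc2c(c1Br)[C@H]1C(I)C(=O)C=C[C@](C)([C@@H]1C(=O)[O-])C2(C)C.[Li+] | intermediate
20 | salimabromide | CCc1c(Br)cc2c(c1Br)[C@H]1[C@@H]3OC(=O)[C@H]1[C@@](C)(C=CC3=O)C2(C)C | target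

**Step count and risks**

Total steps: 13. Longest linear sequence: 12 (steps 1–6 and 8–13; step 7 is a one-step branch).

Steps most likely to fail:

Step 8 (Proposed new method). The neutral hydrogen-bond donor may ionise the cyclopropyl chloride too slowly or hold the ion pair too loosely. The cation would then lose a proton, or be attacked with poor enantiofacial selectivity, before the cycloaddition is complete. The fallback uses known chemistry, runs stepwise and ends with a resolution; it sets out from 9 and comes back at 14. Warming 9 in CHCl3 (40 °C) should bring about the known cyclopropyl-to-allyl ring enlargement with chloride return and give racemic 6,8-dibromo-1-chloro-7-ethyl-2-methoxy-3,4,4-trimethyl-1,4-dihydronaphthalene F1. Treating F1 with AgOCOCF3 and Na2CO3 in CH2Cl2 at −30 °C in the presence of 11 (silver-promoted (4+3) cycloaddition of a 2-methoxyallyl halide with a diene) should give 14 as the racemate, that is together with (5S,10R)-2,4-dibromo-7-[(tert-butyldimethylsilyl)oxy]-3-ethyl-10,11,11-trimethyl-6,9,10,11-tetrahydro-5H-5,10-methanobenzo[9]annulen-12-one F2. Preparative HPLC on a chiral stationary phase separates 14 from F2.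

Step 9. Steric shielding of the bridging carbonyl group (methyl and gem-dimethyl groups on one side, the arene with its peri-bromine on the other) may keep the bulky phosphorus ylide from adding. The fallback is a Peterson route that sets out from 14 and comes back at 15. [Methoxy(trimethylsilyl)methyl]lithium, pre-formed from (methoxymethyl)trimethylsilane and s-BuLi in THF at −78 °C, is a smaller and more nucleophilic carbanion. It should add to the ketone to give the β-hydroxysilane 12-hydroxy-12-[methoxy(trimethylsilyl)methyl] analogue of 14 F3 (bridgeheads as in 14). KH in THF then effects the syn-elimination to 15.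

Step 13. Iodination may occur mainly on the face that carries the carboxylate, and the epimerisation by iodide exchange that the displacement needs may be slower than decomposition of the α-iodo enone. The fallback transfers electrophilic oxygen and then forms the ester; it sets out from 18 and comes back at 20. KN(SiMe3)2 (2.4 equiv) in THF at −78 °C followed by 3-phenyl-2-(phenylsulfonyl)oxaziridine should hydroxylate the enolate to give 2,4-dibromo-3-ethyl-6-hydroxy-10,11,11-trimethyl-7-oxo-6,7,10,11-tetrahydro-5H-5,10-methanobenzo[9]annulene-12-carboxylic acid F4 (either C6 epimer). The epimer with hydroxyl cis to the carboxyl group should close to 20 on warming with TsOH·H2O (cat.) in PhMe. The trans epimer is closed with inversion under Mitsunobu conditions (PPh3, diisopropyl azodicarboxylate, THF).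

**Further compounds**

F1 | step 8 | 6,8-dibromo-1-chloro-7-ethyl-2-methoxy-3,4,4-trimethyl-1,4-dihydronaphthalene (racemic) | CCc1c(Br)cc2c(c1Br)C(Cl)C(OC)=C(C)C2(C)C
F2 | step 8 | (5S,10R)-2,4-dibromo-7-[(tert-butyldimethylsilyl)oxy]-3-ethyl-10,11,11-trimethyl-6,9,10,11-tetrahydro-5H-5,10-methanobenzo[9]annulen-12-one (enantiomer of 14) | CCc1c(Br)cc2c(c1Br)[C@@H]1CC(O[Si](C)(C)C(C)(C)C)=CC[C@@](C)(C1=O)C2(C)C
F3 | step 9 | 12-hydroxy-12-[methoxy(trimethylsilyl)methyl] analogue of 14 (β-hydroxysilane; new centres undefined) | CCc1c(Br)cc2c(c1Br)[C@H]1CC(O[Si](C)(C)C(C)(C)C)=CC[C@](C)(C1(O)C(OC)[Si](C)(C)C)C2(C)C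
F4 | step 13 | 2,4-dibromo-3-ethyl-6-hydroxy-10,11,11-trimethyl-7-oxo-6,7,10,11-tetrahydro-5H-5,10-methanobenzo[9]annulene-12-carboxylic acid (5S,10R,12R; C6 undefined) | CCc1c(Br)cc2c(c1Br)[C@H]1C(O)C(=O)C=C[C@](C)([C@@H]1C(=O)O)C2(C)C
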